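**Plan**

1. Numbering used throughout: C1 = benzylic CH2; ring A = C2 (CH bearing C1), C3 (C=CH2), C4, C5, C6 (CHBr), C7 (quaternary, CH3); chain C8, C9, C10 (CHBr), C11 (C(OH)CH3), C12, C13, C14 (ester CH), C15(=C16H2)CH3; arene C1′ (carboxyl), C3′ (CH2), C4′ (OH).
2. Cuts, latest first: the macrolactone O–C14 bond; C14–C15 (isopropenyl anion on a lactone carbonyl); C10–Br and C11–O together (bromolactonisation of an (E)-C10=C11 acid); C12–C13 (Claisen) and C10–C11 (isopropenyl Grignard on a C10 aldehyde); C1–C3′ (Negishi); C2–C7 and C6–Br (bromonium closure of ring A onto a β-keto ester); C4–C5 (acetoacetate dianion alkylation).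
3. Enabling feature: C14 lies four carbons from C11 (C11–C12–C13–C14), so a C14 carboxyl oxygen reaches C11 of the C10=C11 alkene through a five-membered γ-lactone closure while bromine adds to C10; the lactone carbonyl later becomes the C14 carbinol.
4. Forward order: C1–C10 chain (steps 1–4), ring A (steps 5–7), arene attached (step 12), C11–C14 arm (steps 15–17), temporary γ-lactone (step 18), isopropenyl ketone and C14 alcohol (steps 19–20), 15-membered macrolactone last (step 22).
5. Stereochemistry: C6/C7 from a catalyst-controlled anti bromo-cyclisation of the (E)-C6=C7 alkene, C2 from the chair closure with the ester equatorial; C10/C11 from the catalyst-controlled anti bromolactonisation of the (E)-C10=C11 alkene; C14 from a CBS reduction, retained in an acyl-activation macrolactonisation; the two alkene geometries from a syn carboalumination and a chair Johnson–Claisen rearrangement.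

Key step: step 18

Assumption: the catalyst in steps 5 and 18 is a 9-O-(N-arylthiocarbamoyl) cinchona alkaloid; whether the quinidine- or the quinine-derived pseudo-enantiomer gives the drawn configuration is settled in a first small run ("matched catalyst"), and the (R)-CBS assignment in step 20 takes isopropenyl as the large group.

**Route**

Step 1
Reactants: 1 pent-4-yn-1-ol
Product: 2 triisopropyl(pent-4-yn-1-yloxy)silane
Conditions: TIPSCl, imidazole, CH2Cl2, 0 °C to rt
Reagents that add atoms: chlorotriisopropylsilane, CC(C)[Si](Cl)(C(C)C)C(C)C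
Why: Imidazole-promoted silylation of the primary alcohol gives a bulky silyl ether that tolerates AlMe3 and SnCl4 and is too hindered for the C10 oxygen, which sits 5-exo to C7, to intercept the later bromonium ion.

Step 2
Reactants: 2 triisopropyl(pent-4-yn-1-yloxy)silane
Product: 5 (E)-3-methyl-6-(triisopropylsilyloxy)hex-2-en-1-ol, via alkenyldimethylalane 3 (not isolated), via lithium alkenylaluminate 4 (not isolated)
Conditions: AlMe3, Cp2ZrCl2 (0.25 equiv), CH2Cl2, 0 °C to rt; n-BuLi, THF, −78 °C; (CH2O)n, −78 °C to rt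
Reagents that add atoms: trimethylaluminium, C[Al](C)C; formaldehyde (as paraformaldehyde), C=O
Why: Negishi carboalumination adds CH3 and Al syn across the terminal alkyne with Al at the terminus, and the aluminate is hydroxymethylated with retention, which fixes the (E)-C6=C7 geometry (no stereocentre is formed).

Step 3
Reactants: 5 (E)-3-methyl-6-(triisopropylsilyloxy)hex-2-en-1-ol
Product: 6 (E)-(6-bromo-4-methylhex-4-en-1-yloxy)triisopropylsilane
Conditions: CBr4, PPh3, CH2Cl2, 0 °C
Reagents that add atoms: tetrabromomethane, BrC(Br)(Br)Br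
Why: Appel bromination displaces the alkoxyphosphonium ion of the primary allylic alcohol by bromide under neutral conditions that keep the silyl ether and the alkene geometry.

Step 4
Reactants: 6 (E)-(6-bromo-4-methylhex-4-en-1-yloxy)triisopropylsilane; 7 methyl acetoacetate
Product: 9 methyl (E)-7-methyl-3-oxo-10-(triisopropylsilyloxy)dec-6-enoate, via acetoacetate dianion 8 (not isolated)
Conditions: NaH, THF, 0 °C; n-BuLi, 0 °C; then 6, 0 °C
Reagents that add atoms: none
Why: In the acetoacetate dianion alkylation the more basic terminal carbanion attacks the allylic bromide by SN2, which forms C4–C5 and leaves the β-keto ester intact.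

Step 5
Reactants: 9 methyl (E)-7-methyl-3-oxo-10-(triisopropylsilyloxy)dec-6-enoate
Product: 10 methyl (2Z)-2-[(5S,6R)-5-bromo-6-methyl-6-(3-(triisopropylsilyloxy)propyl)oxan-2-ylidene]acetate
Conditions: NBS, matched cinchona amine–thiocarbamate catalyst (10 mol %), CHCl3/toluene, −78 °C
Reagents that add atoms: N-bromosuccinimide, O=C1CCC(=O)N1Br
Why: Catalytic enantioselective bromo-cycloetherification of an olefinic 1,3-dicarbonyl compound, in which the catalyst delivers Br+ to one face of the (E)-C6=C7 alkene and the enol oxygen opens the bromonium ion at the tertiary carbon C7 anti to bromine (six-membered ring), so that C6 and C7 are set together, relatively by anti addition to the E alkene and absolutely by the catalyst, the enol being engaged as the nucleophile so that C2 is not brominated.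

Step 6
Reactants: 10 methyl (2Z)-2-[(5S,6R)-5-bromo-6-methyl-6-(3-(triisopropylsilyloxy)propyl)oxan-2-ylidene]acetate
Product: 11 methyl (1S,2S,3S)-3-bromo-2-methyl-6-oxo-2-[3-(triisopropylsilyloxy)propyl]cyclohexane-1-carboxylate
Conditions: SnCl4 (1.2 equiv), CH2Cl2, −78 to −40 °C
Reagents that add atoms: none
Why: Proposed new method: SnCl4 chelates the vinylogous carbonate, the equatorial C6 bromine lies antiperiplanar to the C7–O bond and expels the tin enolate to re-form the same bridged bromonium ion, and the tethered enolate carbon C2 then attacks C7 irreversibly through a chair (the Z enolate places the ester equatorial and the acidic C2–H allows equilibration to that epimer), which amounts to an O-to-C 1,3-shift with retention at C6 and C7; the closest known reaction types are the acid-induced O-to-C isomerisation of selenoetherification products of alkenyl β-keto esters, the SnCl4 cyclisation of unsaturated β-keto esters to 2-carbomethoxycyclohexanones, the Lewis-acid ionisation of enantiopure β-bromo tertiary esters to bromonium ions in polyene cyclisations and the Petasis–Ferrier rearrangement.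

Step 7
Reactants: 11 methyl (1S,2S,3S)-3-bromo-2-methyl-6-oxo-2-[3-(triisopropylsilyloxy)propyl]cyclohexane-1-carboxylate
Product: 12 methyl (1R,2S,3S)-3-bromo-2-methyl-6-methylidene-2-[3-(triisopropylsilyloxy)propyl]cyclohexane-1-carboxylate
Conditions: Zn, CH2Br2, TiCl4, THF/CH2Cl2, 0 °C to rt
Reagents that add atoms: dibromomethane, BrCBr
Why: Takai–Lombardo methylenation uses a non-basic gem-dimetallic methylene reagent that converts the hindered, enolisable ketone into the methylidene group in the presence of the ester without epimerising C2 or eliminating HBr.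

Step 8
Reactants: 12 methyl (1R,2S,3S)-3-bromo-2-methyl-6-methylidene-2-[3-(triisopropylsilyloxy)propyl]cyclohexane-1-carboxylate
Product: 13 [(1R,2S,3S)-3-bromo-2-methyl-6-methylidene-2-(3-(triisopropylsilyloxy)propyl)cyclohexyl]methanol
Conditions: i-Bu2AlH, CH2Cl2, −78 to 0 °C
Reagents that add atoms: none
Why: Hydride reduction of the ester with i-Bu2AlH gives the primary alcohol at low temperature without touching the hindered secondary bromide, the alkene or the silyl ether.

Step 9
Reactants: 13 [(1R,2S,3S)-3-bromo-2-methyl-6-methylidene-2-(3-(triisopropylsilyloxy)propyl)cyclohexyl]methanol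
Product: 14 (1R,2S,3S)-3-bromo-1-(iodomethyl)-2-methyl-6-methylidene-2-[3-(triisopropylsilyloxy)propyl]cyclohexane
Conditions: I2, PPh3, imidazole, CH2Cl2, 0 °C to rt
Reagents that add atoms: iodine, II
Why: Appel-type iodination replaces the primary hydroxyl by iodide through SN2 on the alkoxyphosphonium ion and provides the handle for zinc insertion.

Step 10
Reactants: 15 3-bromo-4-hydroxybenzoic acid
Product: 16 tert-butyl 3-bromo-4-hydroxybenzoate
Conditions: Me2NCH(Ot-Bu)2, toluene, 80 °C
Reagents that add atoms: N,N-dimethylformamide di-tert-butyl acetal, CN(C)C(OC(C)(C)C)OC(C)(C)C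
Why: Esterification with the formamide acetal alkylates the carboxylate in preference to the less acidic phenol and installs an ester that resists the organometallic reagents used later.

Step 11
Reactants: 16 tert-butyl 3-bromo-4-hydroxybenzoate
Product: 17 tert-butyl 3-bromo-4-(triisopropylsilyloxy)benzoate
Conditions: TIPSCl, imidazole, DMF, rt
Reagents that add atoms: chlorotriisopropylsilane, CC(C)[Si](Cl)(C(C)C)C(C)C
Why: Imidazole-promoted silylation of the phenol gives the most base-stable common aryl silyl ether, which survives mild acid and carbanions and is removed by fluoride at the end.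

Step 12
Reactants: 14 (1R,2S,3S)-3-bromo-1-(iodomethyl)-2-methyl-6-methylidene-2-[3-(triisopropylsilyloxy)propyl]cyclohexane; 17 tert-butyl 3-bromo-4-(triisopropylsilyloxy)benzoate
Product: 19 tert-butyl 3-{[(1R,2S,3S)-3-bromo-2-methyl-6-methylidene-2-(3-(triisopropylsilyloxy)propyl)cyclohexyl]methyl}-4-(triisopropylsilyloxy)benzoate, via alkylzinc iodide 18 (not isolated)
Conditions: Zn dust, LiCl, THF, 25 °C; then 17, Pd(OAc)2 (3 mol %), SPhos (6 mol %), THF, 40 °C
Reagents that add atoms: none
Why: Negishi sp3–sp2 cross-coupling, in which zinc inserts into the primary C–I bond while the hindered secondary C6–Br bond stays inert at room temperature, and the alkylzinc iodide transmetalates to the arylpalladium bromide from 17 so that reductive elimination forms C1–C3′ without touching C2.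

Step 13
Reactants: 19 tert-butyl 3-{[(1R,2S,3S)-3-bromo-2-methyl-6-methylidene-2-(3-(triisopropylsilyloxy)propyl)cyclohexyl]methyl}-4-(triisopropylsilyloxy)benzoate
Product: 20 tert-butyl 3-{[(1R,2S,3S)-3-bromo-2-(3-hydroxypropyl)-2-methyl-6-methylidenecyclohexyl]methyl}-4-(triisopropylsilyloxy)benzoate
Conditions: aqueous HF, MeCN, 0 °C to rt
Reagents that add atoms: none
Why: Under acidic fluoride conditions the more basic alkyl silyl ether oxygen is cleaved much faster than the aryl silyl ether (selective desilylation), and the weak acid HF leaves the methylidene group and the tert-butyl ester untouched.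

Step 14
Reactants: 20 tert-butyl 3-{[(1R,2S,3S)-3-bromo-2-(3-hydroxypropyl)-2-methyl-6-methylidenecyclohexyl]methyl}-4-(triisopropylsilyloxy)benzoate
Product: 21 tert-butyl 3-{[(1R,2S,3S)-3-bromo-2-methyl-6-methylidene-2-(3-oxopropyl)cyclohexyl]methyl}-4-(triisopropylsilyloxy)benzoate
Conditions: Dess–Martin periodinane, CH2Cl2, 0 °C to rt
Reagents that add atoms: none
Why: Dess–Martin oxidation takes the primary alcohol to the C10 aldehyde under neutral conditions without over-oxidation.

Step 15
Reactants: 21 tert-butyl 3-{[(1R,2S,3S)-3-bromo-2-methyl-6-methylidene-2-(3-oxopropyl)cyclohexyl]methyl}-4-(triisopropylsilyloxy)benzoate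
Product: 22 tert-butyl 3-{[(1R,2S,3S)-3-bromo-2-(3-hydroxy-4-methylpent-4-en-1-yl)-2-methyl-6-methylidenecyclohexyl]methyl}-4-(triisopropylsilyloxy)benzoate
Conditions: CH2=C(CH3)MgBr, THF, −78 °C
Reagents that add atoms: isopropenylmagnesium bromide, CC(=C)[Mg]Br
Why: Grignard 1,2-addition to the aldehyde at low temperature outpaces attack on the tert-butyl ester and gives the 2-methylallylic alcohol, whose C10 configuration is left uncontrolled because the next step erases it.

Step 16
Reactants: 22 tert-butyl 3-{[(1R,2S,3S)-3-bromo-2-(3-hydroxy-4-methylpent-4-en-1-yl)-2-methyl-6-methylidenecyclohexyl]methyl}-4-(triisopropylsilyloxy)benzoate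
Product: 25 tert-butyl 3-{[(1R,2S,3S)-3-bromo-2-[(3E)-7-methoxy-4-methyl-7-oxohept-3-en-1-yl]-2-methyl-6-methylidenecyclohexyl]methyl}-4-(triisopropylsilyloxy)benzoate, via mixed orthoester 23 (not isolated), via ketene acetal 24 (not isolated)
Conditions: CH3C(OMe)3, EtCO2H (cat.), xylene, 135 °C, MeOH distilled off
Reagents that add atoms: trimethyl orthoacetate, COC(C)(OC)OC
Why: Johnson–Claisen rearrangement, in which the ketene acetal formed by orthoester exchange rearranges through a chair with the C9 chain equatorial, which forms C12–C13, makes the former carbinol oxygen the C14 carbonyl oxygen and gives the (E)-C10=C11 alkene.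

Step 17
Reactants: 25 tert-butyl 3-{[(1R,2S,3S)-3-bromo-2-[(3E)-7-methoxy-4-methyl-7-oxohept-3-en-1-yl]-2-methyl-6-methylidenecyclohexyl]methyl}-4-(triisopropylsilyloxy)benzoate
Product: 26 tert-butyl 3-{[(1R,2S,3S)-3-bromo-2-[(3E)-6-carboxy-4-methylhex-3-en-1-yl]-2-methyl-6-methylidenecyclohexyl]methyl}-4-(triisopropylsilyloxy)benzoate
Conditions: Me3SnOH, 1,2-dichloroethane, 75 °C; dilute aqueous HCl work-up
Reagents that add atoms: trimethyltin hydroxide, C[Sn](C)(C)O
Why: Tin hydroxide-mediated ester hydrolysis cleaves the unhindered methyl ester under nearly neutral conditions and should leave the tert-butyl benzoate, the base-sensitive aryl silyl ether and the secondary bromide intact.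

Step 18
Reactants: 26 tert-butyl 3-{[(1R,2S,3S)-3-bromo-2-[(3E)-6-carboxy-4-methylhex-3-en-1-yl]-2-methyl-6-methylidenecyclohexyl]methyl}-4-(triisopropylsilyloxy)benzoate
Product: 27 tert-butyl 3-{[(1R,2S,3S)-3-bromo-2-{(3R)-3-bromo-3-[(2S)-2-methyl-5-oxooxolan-2-yl]propyl}-2-methyl-6-methylidenecyclohexyl]methyl}-4-(triisopropylsilyloxy)benzoate
Conditions: NBS, matched cinchona amine–thiocarbamate catalyst (10 mol %), CHCl3/toluene, −78 °C
Reagents that add atoms: N-bromosuccinimide, O=C1CCC(=O)N1Br
Why: The quinuclidine nitrogen of the catalyst binds the C14 carboxylic acid as an ion pair while the thiocarbamate sulfur relays Br+ from NBS to one face of the (E)-C10=C11 alkene, and the carboxylate oxygen then opens the bromonium ion at the more substituted carbon C11 from the side opposite to bromine. The closest known reaction type is the catalytic enantioselective bromolactonisation of 4-substituted and trisubstituted alk-4-enoic acids with NBS and cinchona amine–thiocarbamates. The one ring closed is the γ-lactone O–C11–C12–C13–C14, formed in the 5-exo mode, which here is also the Markovnikov mode, so the 6-endo δ-lactone is not expected. C10 and C11 are created together: the anti relationship of Br and O follows from stereospecific anti addition to the E alkene, and the absolute configuration (10R,11S) comes from the catalyst, since the nearest ring A stereocentre, C7, is separated from C10 by C8 and C9 and exerts little bias. The step needs chemoselectivity for C10=C11 over the C3 methylidene and the arene, which the tethered carboxylate secures by trapping this bromonium ion as it forms, whereas bromine transfer to the methylidene is reversible and unproductive and the benzoate ring is deactivated; it also needs face selectivity, and because ring A is already a single enantiomer any face error would appear as a separable diastereomer and not as lost enantiopurity.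

Step 19
Reactants: 27 tert-butyl 3-{[(1R,2S,3S)-3-bromo-2-{(3R)-3-bromo-3-[(2S)-2-methyl-5-oxooxolan-2-yl]propyl}-2-methyl-6-methylidenecyclohexyl]methyl}-4-(triisopropylsilyloxy)benzoate
Product: 29 tert-butyl 3-{[(1R,2S,3S)-3-bromo-2-[(3R,4S)-3-bromo-4-hydroxy-4,8-dimethyl-7-oxonon-8-en-1-yl]-2-methyl-6-methylidenecyclohexyl]methyl}-4-(triisopropylsilyloxy)benzoate, via lithium hemiketalate 28 (not isolated)
Conditions: CH2=C(CH3)Li (from 2-bromopropene, t-BuLi, Et2O, −78 °C), THF, −78 °C; AcOH, −78 °C
Reagents that add atoms: isopropenyllithium, [Li]C(C)=C (made from 2-bromopropene, BrC(C)=C)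
Why: Acyl addition of an alkenyllithium to a γ-lactone should stop at the lithium hemiketalate at −78 °C, so that one isopropenyl group is delivered to C14, the tert-butyl ester and the bromides are spared, and the C11 oxygen is released as the free tertiary alcohol only on acidic quench, which avoids epoxide closure onto C10.

Step 20
Reactants: 29 tert-butyl 3-{[(1R,2S,3S)-3-bromo-2-[(3R,4S)-3-bromo-4-hydroxy-4,8-dimethyl-7-oxonon-8-en-1-yl]-2-methyl-6-methylidenecyclohexyl]methyl}-4-(triisopropylsilyloxy)benzoate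
Product: 30 tert-butyl 3-{[(1R,2S,3S)-3-bromo-2-[(3R,4S,7S)-3-bromo-4,7-dihydroxy-4,8-dimethylnon-8-en-1-yl]-2-methyl-6-methylidenecyclohexyl]methyl}-4-(triisopropylsilyloxy)benzoate
Conditions: (R)-2-methyl-CBS-oxazaborolidine (20 mol %), catecholborane (excess), toluene, −78 °C
Reagents that add atoms: none
Why: Corey–Bakshi–Shibata reduction delivers hydride to one face of the enone carbonyl with isopropenyl as the large substituent, so the (R)-catalyst should give the (14S)-allylic alcohol by reagent control and in the 1,2-mode, the remote stereocentres having no influence.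

Step 21
Reactants: 30 tert-butyl 3-{[(1R,2S,3S)-3-bromo-2-[(3R,4S,7S)-3-bromo-4,7-dihydroxy-4,8-dimethylnon-8-en-1-yl]-2-methyl-6-methylidenecyclohexyl]methyl}-4-(triisopropylsilyloxy)benzoate
Product: 32 3-{[(1R,2S,3S)-3-bromo-2-[(3R,4S,7S)-3-bromo-4,7-dihydroxy-4,8-dimethylnon-8-en-1-yl]-2-methyl-6-methylidenecyclohexyl]methyl}-4-(triisopropylsilyloxy)benzoic acid, via tris-trimethylsilyl derivative 31 (not isolated)
Conditions: TMSOTf, 2,6-lutidine, CH2Cl2, 0 °C; then aqueous citric acid, MeOH/THF, rt
Reagents that add atoms: none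
Why: Silyl triflate-mediated tert-butyl ester cleavage (loss of isobutene from the O-silylated ester) avoids protic acid that would isomerise the methylidene group or ionise the allylic alcohol, and the transient trimethylsilyl ester and ethers are hydrolysed by dilute citric acid while the aryl silyl ether stays.

Step 22
Reactants: 32 3-{[(1R,2S,3S)-3-bromo-2-[(3R,4S,7S)-3-bromo-4,7-dihydroxy-4,8-dimethylnon-8-en-1-yl]-2-methyl-6-methylidenecyclohexyl]methyl}-4-(triisopropylsilyloxy)benzoic acid
Product: 34 4′-O-triisopropylsilyl bromophycolide E, via mixed anhydride 33 (not isolated)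
Conditions: 2-methyl-6-nitrobenzoic anhydride (MNBA), DMAP, CH2Cl2, rt, slow addition at high dilution
Reagents that add atoms: none
Why: Shiina macrolactonisation activates the benzoic acid as a mixed anhydride that DMAP transfers to the secondary allylic C14 hydroxyl, closing the 15-membered ring at room temperature with retention at C14, the tertiary C11 hydroxyl being too hindered to compete.

Step 23
Reactants: 34 4′-O-triisopropylsilyl bromophycolide E
Product: 35 bromophycolide E
Conditions: TBAF, AcOH (1:1), THF, 0 °C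
Reagents that add atoms: none
Why: Fluoride-mediated desilylation frees the phenol, and buffering with acetic acid keeps the medium non-basic so that the C10 bromide and C11 hydroxyl do not close to an epoxide and the macrolactone is not opened.

**Compound list**

1 | pent-4-yn-1-ol | OCCCC#C | starting material
2 | triisopropyl(pent-4-yn-1-yloxy)silane | C#CCCCO[Si](C(C)C)(C(C)C)C(C)C | intermediate
3 | (E)-dimethyl[2-methyl-5-(triisopropylsilyloxy)pent-1-en-1-yl]alane | C[Al](C)/C=C(\C)CCCO[Si](C(C)C)(C(C)C)C(C)C | intermediate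
4 | lithium butyl(dimethyl)[(E)-2-methyl-5-(triisopropylsilyloxy)pent-1-en-1-yl]aluminate | [Li+].CCCC[Al-](C)(C)/C=C(\C)CCCO[Si](C(C)C)(C(C)C)C(C)C | intermediate
5 | (E)-3-methyl-6-(triisopropylsilyloxy)hex-2-en-1-ol | OC/C=C(\C)CCCO[Si](C(C)C)(C(C)C)C(C)C | intermediate
6 | (E)-(6-bromo-4-methylhex-4-en-1-yloxy)triisopropylsilane | BrC/C=C(\C)CCCO[Si](C(C)C)(C(C)C)C(C)C | intermediate
7 | methyl acetoacetate | COC(=O)CC(C)=O | starting material
8 | methyl acetoacetate dianion, sodium lithium salt | [Na+].[Li+].[CH2-]C(=O)[CH-]C(=O)OC | intermediate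
9 | methyl (E)-7-methyl-3-oxo-10-(triisopropylsilyloxy)dec-6-enoate | COC(=O)CC(=O)CC/C=C(\C)CCCO[Si](C(C)C)(C(C)C)C(C)C | intermediate
10 | methyl (2Z)-2-[(5S,6R)-5-bromo-6-methyl-6-(3-(triisopropylsilyloxy)propyl)oxan-2-ylidene]acetate (skeleton 6S,7R; alkene geometry inconsequential) | CC(C)[Si](C(C)C)(C(C)C)OCCC[C@@]1(C)O/C(=C\C(=O)OC)CC[C@@H]1Br | intermediate
11 | methyl (1S,2S,3S)-3-bromo-2-methyl-6-oxo-2-[3-(triisopropylsilyloxy)propyl]cyclohexane-1-carboxylate (skeleton 2S,6S,7S; Br, ester and C8 chain equatorial, CH3 axial) | CC(C)[Si](C(C)C)(C(C)C)OCCC[C@@]1(C)[C@H](C(=O)OC)C(=O)CC[C@@H]1Br | intermediate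
12 | methyl (1R,2S,3S)-3-bromo-2-methyl-6-methylidene-2-[3-(triisopropylsilyloxy)propyl]cyclohexane-1-carboxylate | CC(C)[Si](C(C)C)(C(C)C)OCCC[C@@]1(C)[C@H](C(=O)OC)C(=C)CC[C@@H]1Br | intermediate
13 | [(1R,2S,3S)-3-bromo-2-methyl-6-methylidene-2-(3-(triisopropylsilyloxy)propyl)cyclohexyl]methanol | CC(C)[Si](C(C)C)(C(C)C)OCCC[C@@]1(C)[C@H](CO)C(=C)CC[C@@H]1Br | intermediate
14 | (1R,2S,3S)-3-bromo-1-(iodomethyl)-2-methyl-6-methylidene-2-[3-(triisopropylsilyloxy)propyl]cyclohexane | CC(C)[Si](C(C)C)(C(C)C)OCCC[C@@]1(C)[C@H](CI)C(=C)CC[C@@H]1Br | intermediate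
15 | 3-bromo-4-hydroxybenzoic acid | OC(=O)c1ccc(O)c(Br)c1 | starting material
16 | tert-butyl 3-bromo-4-hydroxybenzoate | CC(C)(C)OC(=O)c1ccc(O)c(Br)c1 | intermediate
17 | tert-butyl 3-bromo-4-(triisopropylsilyloxy)benzoate | CC(C)[Si](C(C)C)(C(C)C)Oc1ccc(cc1Br)C(=O)OC(C)(C)C | intermediate
18 | {[(1R,2S,3S)-3-bromo-2-methyl-6-methylidene-2-(3-(triisopropylsilyloxy)propyl)cyclohexyl]methyl}zinc iodide | CC(C)[Si](C(C)C)(C(C)C)OCCC[C@@]1(C)[C@H](C[Zn]I)C(=C)CC[C@@H]1Br | intermediate
19 | tert-butyl 3-{[(1R,2S,3S)-3-bromo-2-methyl-6-methylidene-2-(3-(triisopropylsilyloxy)propyl)cyclohexyl]methyl}-4-(triisopropylsilyloxy)benzoate | CC(C)[Si](C(C)C)(C(C)C)OCCC[C@@]1(C)[C@H](Cc2cc(ccc2O[Si](C(C)C)(C(C)C)C(C)C)C(=O)OC(C)(C)C)C(=C)CC[C@@H]1Br | intermediate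
20 | tert-butyl 3-{[(1R,2S,3S)-3-bromo-2-(3-hydroxypropyl)-2-methyl-6-methylidenecyclohexyl]methyl}-4-(triisopropylsilyloxy)benzoate | OCCC[C@@]1(C)[C@H](Cc2cc(ccc2O[Si](C(C)C)(C(C)C)C(C)C)C(=O)OC(C)(C)C)C(=C)CC[C@@H]1Br | intermediate
21 | tert-butyl 3-{[(1R,2S,3S)-3-bromo-2-methyl-6-methylidene-2-(3-oxopropyl)cyclohexyl]methyl}-4-(triisopropylsilyloxy)benzoate | O=CCC[C@@]1(C)[C@H](Cc2cc(ccc2O[Si](C(C)C)(C(C)C)C(C)C)C(=O)OC(C)(C)C)C(=C)CC[C@@H]1Br | intermediate
22 | tert-butyl 3-{[(1R,2S,3S)-3-bromo-2-(3-hydroxy-4-methylpent-4-en-1-yl)-2-methyl-6-methylidenecyclohexyl]methyl}-4-(triisopropylsilyloxy)benzoate (both C10 epimers) | C=C(C)C(O)CC[C@@]1(C)[C@H](Cc2cc(ccc2O[Si](C(C)C)(C(C)C)C(C)C)C(=O)OC(C)(C)C)C(=C)CC[C@@H]1Br | intermediate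
23 | tert-butyl 3-{[(1R,2S,3S)-3-bromo-2-[3-(1,1-dimethoxyethoxy)-4-methylpent-4-en-1-yl]-2-methyl-6-methylidenecyclohexyl]methyl}-4-(triisopropylsilyloxy)benzoate | COC(C)(OC)OC(C(C)=C)CC[C@@]1(C)[C@H](Cc2cc(ccc2O[Si](C(C)C)(C(C)C)C(C)C)C(=O)OC(C)(C)C)C(=C)CC[C@@H]1Br | intermediate
24 | tert-butyl 3-{[(1R,2S,3S)-3-bromo-2-[3-(1-methoxyethenyloxy)-4-methylpent-4-en-1-yl]-2-methyl-6-methylidenecyclohexyl]methyl}-4-(triisopropylsilyloxy)benzoate | COC(=C)OC(C(C)=C)CC[C@@]1(C)[C@H](Cc2cc(ccc2O[Si](C(C)C)(C(C)C)C(C)C)C(=O)OC(C)(C)C)C(=C)CC[C@@H]1Br | intermediate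
25 | tert-butyl 3-{[(1R,2S,3S)-3-bromo-2-[(3E)-7-methoxy-4-methyl-7-oxohept-3-en-1-yl]-2-methyl-6-methylidenecyclohexyl]methyl}-4-(triisopropylsilyloxy)benzoate | COC(=O)CC/C(C)=C/CC[C@@]1(C)[C@H](Cc2cc(ccc2O[Si](C(C)C)(C(C)C)C(C)C)C(=O)OC(C)(C)C)C(=C)CC[C@@H]1Br | intermediate
26 | tert-butyl 3-{[(1R,2S,3S)-3-bromo-2-[(3E)-6-carboxy-4-methylhex-3-en-1-yl]-2-methyl-6-methylidenecyclohexyl]methyl}-4-(triisopropylsilyloxy)benzoate | OC(=O)CC/C(C)=C/CC[C@@]1(C)[C@H](Cc2cc(ccc2O[Si](C(C)C)(C(C)C)C(C)C)C(=O)OC(C)(C)C)C(=C)CC[C@@H]1Br | intermediate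
27 | tert-butyl 3-{[(1R,2S,3S)-3-bromo-2-{(3R)-3-bromo-3-[(2S)-2-methyl-5-oxooxolan-2-yl]propyl}-2-methyl-6-methylidenecyclohexyl]methyl}-4-(triisopropylsilyloxy)benzoate (skeleton 10R,11S) | O=C1CC[C@](C)(O1)[C@H](Br)CC[C@@]2(C)[C@H](Cc3cc(ccc3O[Si](C(C)C)(C(C)C)C(C)C)C(=O)OC(C)(C)C)C(=C)CC[C@@H]2Br | intermediate
28 | lithium salt of the cyclic hemiketal from addition of isopropenyllithium to the lactone carbonyl (C14) of 27 | [Li+].[O-]C1(C(C)=C)CC[C@](C)(O1)[C@H](Br)CC[C@@]2(C)[C@H](Cc3cc(ccc3O[Si](C(C)C)(C(C)C)C(C)C)C(=O)OC(C)(C)C)C(=C)CC[C@@H]2Br | intermediate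
29 | tert-butyl 3-{[(1R,2S,3S)-3-bromo-2-[(3R,4S)-3-bromo-4-hydroxy-4,8-dimethyl-7-oxonon-8-en-1-yl]-2-methyl-6-methylidenecyclohexyl]methyl}-4-(triisopropylsilyloxy)benzoate | C=C(C)C(=O)CC[C@](C)(O)[C@H](Br)CC[C@@]2(C)[C@H](Cc3cc(ccc3O[Si](C(C)C)(C(C)C)C(C)C)C(=O)OC(C)(C)C)C(=C)CC[C@@H]2Br | intermediate
30 | tert-butyl 3-{[(1R,2S,3S)-3-bromo-2-[(3R,4S,7S)-3-bromo-4,7-dihydroxy-4,8-dimethylnon-8-en-1-yl]-2-methyl-6-methylidenecyclohexyl]methyl}-4-(triisopropylsilyloxy)benzoate | C=C(C)[C@@H](O)CC[C@](C)(O)[C@H](Br)CC[C@@]2(C)[C@H](Cc3cc(ccc3O[Si](C(C)C)(C(C)C)C(C)C)C(=O)OC(C)(C)C)C(=C)CC[C@@H]2Br | intermediate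
31 | trimethylsilyl ester and C11,C14-bis(trimethylsilyl) ether of 32 | C=C(C)[C@@H](O[Si](C)(C)C)CC[C@](C)(O[Si](C)(C)C)[C@H](Br)CC[C@@]2(C)[C@H](Cc3cc(ccc3O[Si](C(C)C)(C(C)C)C(C)C)C(=O)O[Si](C)(C)C)C(=C)CC[C@@H]2Br | intermediate
32 | 3-{[(1R,2S,3S)-3-bromo-2-[(3R,4S,7S)-3-bromo-4,7-dihydroxy-4,8-dimethylnon-8-en-1-yl]-2-methyl-6-methylidenecyclohexyl]methyl}-4-(triisopropylsilyloxy)benzoic acid | C=C(C)[C@@H](O)CC[C@](C)(O)[C@H](Br)CC[C@@]2(C)[C@H](Cc3cc(ccc3O[Si](C(C)C)(C(C)C)C(C)C)C(=O)O)C(=C)CC[C@@H]2Br | intermediate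
33 | mixed anhydride of 32 with 2-methyl-6-nitrobenzoic acid | C=C(C)[C@@H](O)CC[C@](C)(O)[C@H](Br)CC[C@@]2(C)[C@H](Cc3cc(ccc3O[Si](C(C)C)(C(C)C)C(C)C)C(=O)OC(=O)c4c(C)cccc4[N+](=O)[O-])C(=C)CC[C@@H]2Br | intermediate
34 | 4′-O-triisopropylsilyl bromophycolide E | C=C(C)[C@@H]1CC[C@](C)(O)[C@H](Br)CC[C@@]2(C)[C@H](Cc3cc(ccc3O[Si](C(C)C)(C(C)C)C(C)C)C(=O)O1)C(=C)CC[C@@H]2Br | intermediate
35 | bromophycolide E (skeleton 2R,6S,7S,10R,11S,14S) | C=C(C)[C@@H]1CC[C@](C)(O)[C@H](Br)CC[C@@]2(C)[C@H](Cc3cc(ccc3O)C(=O)O1)C(=C)CC[C@@H]2Br | target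

**Step count**

Total: 23 steps. Longest linear sequence: 21 steps (steps 1–9 and 12–23, from pent-4-yn-1-ol); steps 10–11 make the arene partner.

**Steps most likely to fail**

Step 6 (the proposed new method). After ionisation the bromonium ion may lose a proton to give allylic bromides, may be captured by chloride, or may open to a free tertiary cation and lose the C7 configuration before C–C bond formation occurs. The enantioselection of step 5 feeding into it is also untested on a purely alkyl-substituted alkene. The fallback uses known chemistry and an oxygen-initiated ring closure; it sets out from 6 and comes back at 12, replacing steps 4–7. Bromide 6 is alkylated with the lithium enolate of methyl acetate (LDA, THF/DMPU, −78 °C) to methyl (E)-5-methyl-8-(triisopropylsilyloxy)oct-4-enoate F1. Shi epoxidation with the L-fructose-derived ketone catalyst and KHSO5 should give the (6S,7S)-epoxy ester F2. Crossed Claisen condensation with an excess of the same enolate gives the epoxy β-keto ester F3. SnCl4 (CH2Cl2, −78 °C) then triggers the epoxide-initiated cyclisation terminated by the β-keto ester, C2 opening the epoxide at C7 with inversion to the hydroxy keto ester F4 (hydroxyl equatorial at C6). Takai–Lombardo methylenation gives the methylidene hydroxy ester F5, and Dess–Martin oxidation gives the C6 ketone F6. LiB(s-Bu)3H reduces F6 from the equatorial direction to the axial alcohol F7, and Appel bromination (CBr4, PPh3) with inversion at C6 gives 12.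

Step 19. The hemiketalate may collapse before the quench, which would lead to double addition or to epoxide closure of the liberated C11 alkoxide onto C10; the organolithium may also attack the tert-butyl ester. The fallback works at the lactol oxidation level; it sets out from 27 and comes back at 29. Lactone 27 is reduced with i-Bu2AlH (1.1 equiv, CH2Cl2, −78 °C) to the lactol F8. CH2=C(CH3)MgBr (THF, −40 °C) opens F8 through its hydroxy aldehyde form to the C14-epimeric diol F9. Dess–Martin periodinane then oxidises only the secondary allylic hydroxyl, the tertiary C11 hydroxyl being inert, to give 29.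

Step 18. The catalyst may discriminate the two faces of a purely alkyl-substituted trisubstituted alkene poorly, or bromine may be consumed at the C3 methylidene. The fallback keeps the same ring closure but replaces catalyst control by separation and recycling; it sets out from 26 and comes back at 27. Acid 26 is treated with NBS alone (CH2Cl2, −40 °C), which should give the two anti adducts, 27 and the (10S,11R)-bromolactone F10, separable by chromatography because ring A is a single enantiomer. F10 is returned to 26 by Zn dust in AcOH, a stereospecific anti reductive elimination that regenerates the (E)-alkenoic acid, and is resubmitted.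

**Further compounds**

F1 | step 6 | methyl (E)-5-methyl-8-(triisopropylsilyloxy)oct-4-enoate | COC(=O)CC/C=C(\C)CCCO[Si](C(C)C)(C(C)C)C(C)C
F2 | step 6 | methyl 3-[(2S,3S)-3-methyl-3-(3-(triisopropylsilyloxy)propyl)oxiran-2-yl]propanoate | COC(=O)CC[C@@H]1O[C@@]1(C)CCCO[Si](C(C)C)(C(C)C)C(C)C
F3 | step 6 | methyl 5-[(2S,3S)-3-methyl-3-(3-(triisopropylsilyloxy)propyl)oxiran-2-yl]-3-oxopentanoate | COC(=O)CC(=O)CC[C@@H]1O[C@@]1(C)CCCO[Si](C(C)C)(C(C)C)C(C)C
F4 | step 6 | methyl (1S,2S,3S)-3-hydroxy-2-methyl-6-oxo-2-[3-(triisopropylsilyloxy)propyl]cyclohexane-1-carboxylate | CC(C)[Si](C(C)C)(C(C)C)OCCC[C@@]1(C)[C@H](C(=O)OC)C(=O)CC[C@@H]1O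
F5 | step 6 | methyl (1R,2S,3S)-3-hydroxy-2-methyl-6-methylidene-2-[3-(triisopropylsilyloxy)propyl]cyclohexane-1-carboxylate | CC(C)[Si](C(C)C)(C(C)C)OCCC[C@@]1(C)[C@H](C(=O)OC)C(=C)CC[C@@H]1O
F6 | step 6 | methyl (1R,2S)-2-methyl-6-methylidene-3-oxo-2-[3-(triisopropylsilyloxy)propyl]cyclohexane-1-carboxylate | CC(C)[Si](C(C)C)(C(C)C)OCCC[C@@]1(C)[C@H](C(=O)OC)C(=C)CCC1=O
F7 | step 6 | methyl (1R,2S,3R)-3-hydroxy-2-methyl-6-methylidene-2-[3-(triisopropylsilyloxy)propyl]cyclohexane-1-carboxylate | CC(C)[Si](C(C)C)(C(C)C)OCCC[C@@]1(C)[C@H](C(=O)OC)C(=C)CC[C@H]1O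
F8 | step 19 | lactol of 27 (C14 hemiacetal, both anomers) | OC1CC[C@](C)(O1)[C@H](Br)CC[C@@]2(C)[C@H](Cc3cc(ccc3O[Si](C(C)C)(C(C)C)C(C)C)C(=O)OC(C)(C)C)C(=C)CC[C@@H]2Br
F9 | step 19 | C14-epimeric mixture of diol 30 | C=C(C)C(O)CC[C@](C)(O)[C@H](Br)CC[C@@]2(C)[C@H](Cc3cc(ccc3O[Si](C(C)C)(C(C)C)C(C)C)C(=O)OC(C)(C)C)C(=C)CC[C@@H]2Br
F10 | step 18 | (10S,11R) diastereomer of lactone 27 | O=C1CC[C@@](C)(O1)[C@@H](Br)CC[C@@]2(C)[C@H](Cc3cc(ccc3O[Si](C(C)C)(C(C)C)C(C)C)C(=O)OC(C)(C)C)C(=C)CC[C@@H]2Br
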